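Stop this flask early. You must choose between working it up at the end of the feed and leaving it to the longest time allowed.

| setting | ochre | amber | flask |
|---|---|---|---|
| substrate | 0.010 M | 0.015 M | 0.020 M |
| partner | 1.1 equiv (fed, over 12 min) | 1.1 equiv (fed, over 12 min) | 1.10 equiv (fed, over 12 min) |
| remark | run made earlier | run made earlier |  |
| time |  |  | 6.0 h |

| run | time / h | target / % |
|---|---|---|
| ochre | 0.0417 | 2.9 |
| ochre | 0.200 | 17.0 |
| ochre | 0.833 | 15.2 |
| ochre | 4.00 | 14.6 |
| amber | 0.0417 | 4.3 |
| amber | 0.200 | 16.9 |
| amber | 0.833 | 14.7 |
| amber | 4.00 | 14.3 |

(standard deviation of a reading: 0.3 percentage points)

- when, up to 6.0 h, the flask holds most target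
- the amount of target, in percent of the substrate charged, at that time

- the numbers in the tables scatter with a standard deviation of 0.3 percentage points

Both earlier runs show the same shape. The highest reading of target stands at 0.200 h, when the feed ends, and the later readings sag toward a plateau. I carry one number, the keep, the plateau reading divided by the highest reading. The ochre run gives 0.859 and the amber run 0.846, a mean of 0.852.

Suppose the gain and the loss of target both use partner. Then partner and time drop out of the ratio of their rates, as in a selectivity factor. The keep should then not move with concentration, and the two runs differ by 0.0127.

The highest readings agree as well, so I expect about 16.9% in the flask. The early readings rise by a factor 1.48 for a factor 1.50 in concentration. The flask, more concentrated than the amber run, should therefore peak at the end of the feed or a little before it. Waiting should leave 14.4%, a loss of 2.5 points against a scatter of 0.3 points. So my decision is to stop at the end of the feed.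

The forecast says 17.8% at 0.17 h, more than my figure, reasoning that “target consumes partner faster than substrate does”.

The flask gives 17.0% at 0.176 h, and 14.2% at 6.00 h.

    substrate + partner → target (k = 15.0 M⁻¹ min⁻¹)
    substrate + partner → isomer of the product (k = 14.0 M⁻¹ min⁻¹)
    partner + target → over-reaction product (k = 36.0 M⁻¹ min⁻¹)
    partner → decomposed reagent (k = 0.0180 min⁻¹)

The keep of this flask is 0.835, a little below the 0.852 of the runs. At the best time the flask holds 40.8% substrate and 17.0% target. With partner dropped from both, the rate of target lost, 36 M⁻¹ min⁻¹ times target, over the rate of target made, 15 M⁻¹ min⁻¹ times substrate, is then 1.00. The neighbour charged with 0.440 equiv of partner has a keep of 1.00, ending at 14.4% target with 62% of its substrate left.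

(Readings and results are calculated with constants of no real substance, and the scatter is random.)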